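**Strategy**

The ten-membered carbocycle is closed at the bond between the C9 methylene, which hangs on the lactone carbon C8 of the five-membered ring, and the methyl-bearing olefinic carbon C10 (germacrane numbering). The key step exploits this sp3–sp2 junction: a nickel-catalysed reductive cross-electrophile coupling joins the primary C9 bromide of a trans γ-(bromomethyl)butyrolactone with an (E)-alkenyl bromide at C10 in the same molecule, giving in one operation the cyclodeca-1(10),4-diene with the trans-fused lactone and the C6 oxygen in place. The open-chain dibromide precursor comes from an (R)-butyrolactone (C7, C8 by 1,4-addition) and a dihalodiene, united at C5–C6 by a Nozaki–Hiyama–Kishi reaction.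

Key step: step 11

Remark: atoms carry germacrane numbers (C1=C10 with methyl C14, C4=C5 with C15, ester oxygen at C6, C7, lactone oxygen at C8, C9, lactone carbons C11–C13); TBS = tert-butyl(dimethyl)silyl, TES = triethylsilyl; compounds 1, 14, 16, 36 and 37 and the reagents are taken as catalogue materials.

**Route**

Step 1
Reactants: 1 (5R)-5-(hydroxymethyl)oxolan-2-one; 2 tert-butyl(chloro)dimethylsilane
Product: 3 (5R)-5-[(TBS-oxy)methyl]oxolan-2-one
Conditions: TBSCl, imidazole, DMF, 0 → 25 °C
Reagents that add atoms: tert-butyl(chloro)dimethylsilane (CC(C)(C)[Si](C)(C)Cl)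
Why: Imidazole-promoted silylation of the primary alcohol protects the C9 oxygen for the enolate and cuprate steps and leaves the C8 stereocentre of the chiral-pool lactone untouched.

Step 2
Reactants: 3 (5R)-5-[(TBS-oxy)methyl]oxolan-2-one; 4 benzeneselenenyl bromide
Product: 6 (5R)-5-[(TBS-oxy)methyl]furan-2(5H)-one, via 3-phenylselanyl lactone 5 (not isolated)
Conditions: LiN(i-Pr)2, THF, −78 °C; PhSeBr; then H2O2, pyridine, CH2Cl2, 0 → 25 °C
Reagents that add atoms: none
Why: α-Selenenylation of the lithium lactone enolate and syn-elimination of the selenoxide (selenoxide elimination) introduce the butenolide double bond without affecting C8.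

Step 3
Reactants: 6 (5R)-5-[(TBS-oxy)methyl]furan-2(5H)-one; 7 vinylmagnesium bromide
Product: 8 (4S,5R)-4-ethenyl-5-[(TBS-oxy)methyl]oxolan-2-one
Conditions: CH2=CHMgBr, CuI (0.2 equiv), THF, −78 °C; aq NH4Cl
Reagents that add atoms: vinylmagnesium bromide (C=C[Mg]Br)
Why: Copper-catalysed conjugate addition of the vinyl Grignard reagent should occur on the butenolide face anti to the bulky C8 silyloxymethyl group, which sets C7 with the vinyl group (future C6) trans to C9.

Step 4
Reactants: 8 (4S,5R)-4-ethenyl-5-[(TBS-oxy)methyl]oxolan-2-one; 9 dibromotriphenyl-λ5-phosphane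
Product: 10 (4S,5R)-5-(bromomethyl)-4-ethenyloxolan-2-one
Conditions: Ph3PBr2, CH2Cl2, 0 → 25 °C
Reagents that add atoms: dibromotriphenyl-λ5-phosphane (BrP(Br)(c1ccccc1)(c1ccccc1)c1ccccc1)
Why: Ph3PBr2 should convert the primary silyl ether directly into the bromide (Appel-type bromophosphonium activation of oxygen, then SN2 displacement at primary C9), with no stereocentre involved and the vinyl group and lactone left intact.

Step 5
Reactants: 10 (4S,5R)-5-(bromomethyl)-4-ethenyloxolan-2-one; 11 ozone
Product: 13 (2R,3R)-2-(bromomethyl)-5-oxooxolane-3-carbaldehyde, via secondary ozonide 12 (not isolated)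
Conditions: O3, CH2Cl2, −78 °C; then PPh3, −78 → 0 °C; used crude
Reagents that add atoms: ozone ([O-][O+]=O)
Why: Ozonolysis of the monosubstituted alkene with reductive work-up gives the C6 aldehyde; the trans C7/C8 arrangement is the thermodynamically preferred one, and the crude aldehyde is used at once to avoid β-elimination of the lactone carboxylate.

Step 6
Reactants: 16 prop-2-yn-1-ol; 14 5-bromopent-2-yne; 15 magnesium; 17 iodine
Product: 20 (2Z)-2-(iodomethylidene)hept-5-yn-1-ol, via pent-3-ynylmagnesium bromide 18 (not isolated), via alkenylmagnesium alkoxide 19 (not isolated)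
Conditions: Mg, THF, 25 °C; HC≡CCH2OH, CuI (0.1 equiv), Et2O–THF, 0 °C → reflux; then I2, −78 → 0 °C
Reagents that add atoms: 5-bromopent-2-yne (CC#CCCBr); iodine (II)
Why: Copper-catalysed anti-carbomagnesiation of the propargylic magnesium alkoxide delivers the pentynyl group to C4 and magnesium to C5 cis to the CH2O group in a five-membered chelate, and iodinolysis with retention gives the (Z)-iodoalkene that fixes the C4=C5 geometry.

Step 7
Reactants: 20 (2Z)-2-(iodomethylidene)hept-5-yn-1-ol; 2 tert-butyl(chloro)dimethylsilane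
Product: 21 tert-butyl{[(2Z)-2-(iodomethylidene)hept-5-yn-1-yl]oxy}dimethylsilane
Conditions: TBSCl, imidazole, CH2Cl2, 25 °C
Reagents that add atoms: tert-butyl(chloro)dimethylsilane (CC(C)(C)[Si](C)(C)Cl)
Why: Routine silylation of the primary allylic alcohol (C15 oxygen), which must stay protected until the last step.

Step 8
Reactants: 21 tert-butyl{[(2Z)-2-(iodomethylidene)hept-5-yn-1-yl]oxy}dimethylsilane; 22 chlorobis(cyclopentadienyl)hydridozirconium; 23 N-bromosuccinimide
Product: 25 {[(2Z,5E)-6-bromo-2-(iodomethylidene)hept-5-en-1-yl]oxy}(tert-butyl)dimethylsilane, via alkenylzirconocene chloride 24 (not isolated)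
Conditions: Cp2Zr(H)Cl (1.5 equiv), THF, 25 → 45 °C; then NBS, 0 °C
Reagents that add atoms: N-bromosuccinimide (O=C1CCC(=O)N1Br)
Why: Syn-hydrozirconation of the methyl alkyne under equilibrating conditions should place zirconium on the less hindered methyl-bearing carbon C10, and bromodezirconation with retention gives the (E)-2-bromoalkene, that is the C1=C10 geometry of the target.

Step 9
Reactants: 13 (2R,3R)-2-(bromomethyl)-5-oxooxolane-3-carbaldehyde; 25 {[(2Z,5E)-6-bromo-2-(iodomethylidene)hept-5-en-1-yl]oxy}(tert-butyl)dimethylsilane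
Product: 26 (4S,5R)-5-(bromomethyl)-4-{(1R,2Z,6E)-7-bromo-1-hydroxy-3-[(TBS-oxy)methyl]octa-2,6-dien-1-yl}oxolan-2-one
Conditions: CrCl2 (5 equiv), NiCl2 (0.02 equiv), DMSO–THF, 25 °C
Reagents that add atoms: compound 25 (Br/C(C)=C/CC/C(CO[Si](C)(C)C(C)(C)C)=C/I)
Why: Nozaki–Hiyama–Kishi coupling: the alkenylchromium reagent forms chemoselectively at the alkenyl carbon–iodine bond (alkenyl and alkyl bromides stay inert) and adds with retention of the Z olefin geometry, and Felkin–Anh attack anti to the larger C8 ring carbon is expected to set the (6R) carbinol.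

Step 10
Reactants: 26 (4S,5R)-5-(bromomethyl)-4-{(1R,2Z,6E)-7-bromo-1-hydroxy-3-[(TBS-oxy)methyl]octa-2,6-dien-1-yl}oxolan-2-one; 27 triethylsilyl trifluoromethanesulfonate
Product: 28 (4R,5R)-5-(bromomethyl)-4-{(1R,2Z,6E)-7-bromo-3-[(TBS-oxy)methyl]-1-(TES-oxy)octa-2,6-dien-1-yl}oxolan-2-one
Conditions: Et3SiOTf, 2,6-lutidine, CH2Cl2, −78 °C
Reagents that add atoms: triethylsilyl trifluoromethanesulfonate (CC[Si](CC)(CC)OS(=O)(=O)C(F)(F)F)
Why: Silylation of the secondary allylic alcohol under non-nucleophilic conditions blocks the C6 hydroxyl against translactonisation and the later enolate chemistry, with a group that can be removed beside the primary TBS ether.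

Step 11
Reactants: 28 (4R,5R)-5-(bromomethyl)-4-{(1R,2Z,6E)-7-bromo-3-[(TBS-oxy)methyl]-1-(TES-oxy)octa-2,6-dien-1-yl}oxolan-2-one
Product: 29 (3aR,4R,5Z,9E,11aS)-10-methyl-6-[(TBS-oxy)methyl]-4-(TES-oxy)-3a,4,7,8,11,11a-hexahydrocyclodeca[b]furan-2(3H)-one
Conditions: NiBr2(MeOCH2CH2OMe) (0.3 equiv), 4,4′-di-tert-butyl-2,2′-bipyridine (0.3 equiv), NaI (0.5 equiv), Mn powder (4 equiv), DMA, 40 °C, slow addition to 2 mM
Reagents that add atoms: none
Why: Bipyridine-ligated zerovalent nickel inserts into the alkenyl carbon–bromine bond at C10 with retention of the E geometry, a monovalent nickel species abstracts the halogen from the primary C9 bromide (partly exchanged to iodide in situ) to give a primary radical, and this radical is captured by the alkenylnickel centre of the same molecule to give a trivalent alkyl(alkenyl)nickel species that forms the C9–C10 bond by reductive elimination, Mn returning nickel to the zerovalent state. The closest known reaction type is the nickel-catalysed reductive alkenyl–alkyl cross-electrophile coupling of an alkenyl bromide with a primary alkyl halide, used here in its ring-closing form. One ring is closed, the ten-membered carbocycle, by end-to-end C(sp3)–C(sp2) bond formation through an eleven-membered nickelacycle that contracts on reductive elimination; since the radical is captured at the metal, an exo or endo descriptor does not apply. No stereocentre is created: C6, C7 and C8 are spectators and the C1=C10 geometry is inherited from the (E)-alkenyl bromide. The step needs cross-coupling over homo-coupling and cyclisation over oligomerisation, hydrodebromination or reductive opening of the β-acyloxy bromide; the different activation modes of the sp2 and sp3 carbon–bromine bonds, Mn in place of Zn, pseudo-high dilution and the preorganisation by the trans lactone (C6 arm and C9 on opposite faces) and the two trisubstituted olefins should secure this.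

Step 12
Reactants: 29 (3aR,4R,5Z,9E,11aS)-10-methyl-6-[(TBS-oxy)methyl]-4-(TES-oxy)-3a,4,7,8,11,11a-hexahydrocyclodeca[b]furan-2(3H)-one; 30 N,N-dimethylmethaniminium iodide (Eschenmoser's salt); 31 iodomethane
Product: 34 (3aR,4R,5Z,9E,11aS)-10-methyl-3-methylidene-6-[(TBS-oxy)methyl]-4-(TES-oxy)-3a,4,7,8,11,11a-hexahydrocyclodeca[b]furan-2(3H)-one, via Mannich base 32 (not isolated), via trimethylammonium iodide 33 (not isolated)
Conditions: LiN(SiMe3)2, THF, −78 °C; CH2=NMe2+ I−, −78 → 25 °C; MeI, MeOH, 25 °C; aq NaHCO3, EtOAc, 25 °C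
Reagents that add atoms: N,N-dimethylmethaniminium iodide (C=[N+](C)C.[I-])
Why: Mannich reaction of the lithium lactone enolate with Eschenmoser's salt, quaternisation and base-induced loss of trimethylamine (Hofmann-type elimination) should install the exocyclic C11=C13 methylene, the transient C11 stereocentre being destroyed.

Step 13
Reactants: 34 (3aR,4R,5Z,9E,11aS)-10-methyl-3-methylidene-6-[(TBS-oxy)methyl]-4-(TES-oxy)-3a,4,7,8,11,11a-hexahydrocyclodeca[b]furan-2(3H)-one
Product: 35 (3aS,4R,5Z,9E,11aS)-4-hydroxy-10-methyl-3-methylidene-6-[(TBS-oxy)methyl]-3a,4,7,8,11,11a-hexahydrocyclodeca[b]furan-2(3H)-one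
Conditions: HF·pyridine, pyridine, THF, 0 °C
Reagents that add atoms: none
Why: Buffered fluoride should cleave the secondary triethylsilyl ether faster than the primary tert-butyldimethylsilyl ether (selective desilylation), freeing the C6 hydroxyl without touching C6 or the α-methylene lactone.

Step 14
Reactants: 36 (TBS-oxy)acetaldehyde; 37 ethyl 2-(triphenyl-λ5-phosphanylidene)propanoate
Product: 38 ethyl (2E)-2-methyl-4-(TBS-oxy)but-2-enoate
Conditions: CH2Cl2, 25 °C
Reagents that add atoms: ethyl 2-(triphenyl-λ5-phosphanylidene)propanoate (CCOC(=O)C(C)=P(c1ccccc1)(c1ccccc1)c1ccccc1)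
Why: Wittig olefination with the stabilised α-methyl ylide should give the (E)-2-methylbut-2-enoate, the tiglate geometry of the side chain.

Step 15
Reactants: 38 ethyl (2E)-2-methyl-4-(TBS-oxy)but-2-enoate; 39 lithium hydroxide
Product: 40 (2E)-2-methyl-4-(TBS-oxy)but-2-enoic acid
Conditions: LiOH, THF–H2O, 25 °C; then cold 0.5 M HCl to pH 4
Reagents that add atoms: lithium hydroxide ([Li+].[OH-])
Why: Saponification of the ethyl ester should leave the primary silyl ether and the E olefin intact.

Step 16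
Reactants: 35 (3aS,4R,5Z,9E,11aS)-4-hydroxy-10-methyl-3-methylidene-6-[(TBS-oxy)methyl]-3a,4,7,8,11,11a-hexahydrocyclodeca[b]furan-2(3H)-one; 40 (2E)-2-methyl-4-(TBS-oxy)but-2-enoic acid
Product: 41 (3aR,4R,5Z,9E,11aS)-10-methyl-3-methylidene-2-oxo-6-[(TBS-oxy)methyl]-2,3,3a,4,7,8,11,11a-octahydrocyclodeca[b]furan-4-yl (2E)-2-methyl-4-(TBS-oxy)but-2-enoate
Conditions: DCC, DMAP (0.3 equiv), CH2Cl2, 0 → 25 °C
Reagents that add atoms: compound 40 (OC(=O)/C(C)=C/CO[Si](C)(C)C(C)(C)C)
Why: Steglich esterification acylates the C6 hydroxyl with retention, since the C6–O bond is not broken, and DMAP catalysis should overcome the low reactivity of the α-methyl enoic acid.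

Step 17
Reactants: 41 (3aR,4R,5Z,9E,11aS)-10-methyl-3-methylidene-2-oxo-6-[(TBS-oxy)methyl]-2,3,3a,4,7,8,11,11a-octahydrocyclodeca[b]furan-4-yl (2E)-2-methyl-4-(TBS-oxy)but-2-enoate
Product: 42 (3aR,4R,5Z,9E,11aS)-6-(hydroxymethyl)-10-methyl-3-methylidene-2-oxo-2,3,3a,4,7,8,11,11a-octahydrocyclodeca[b]furan-4-yl (2E)-4-hydroxy-2-methylbut-2-enoate
Conditions: HF·pyridine, THF, 0 → 25 °C
Reagents that add atoms: none
Why: Fluoride-mediated desilylation under mildly acidic conditions should remove both primary TBS ethers while sparing the α-methylene lactone and the allylic ester and avoiding base-induced acyl migration or translactonisation.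

**Compound list**

1 | (5R)-5-(hydroxymethyl)oxolan-2-one | O=C1CC[C@H](CO)O1 | starting material
2 | tert-butyl(chloro)dimethylsilane | CC(C)(C)[Si](C)(C)Cl | starting material
3 | (5R)-5-[(TBS-oxy)methyl]oxolan-2-one | O=C1CC[C@H](CO[Si](C)(C)C(C)(C)C)O1 | intermediate
4 | benzeneselenenyl bromide | Br[Se]c1ccccc1 | starting material
5 | (5R)-3-(phenylselanyl)-5-[(TBS-oxy)methyl]oxolan-2-one (C3 epimers) | O=C1C([Se]c2ccccc2)C[C@H](CO[Si](C)(C)C(C)(C)C)O1 | intermediate
6 | (5R)-5-[(TBS-oxy)methyl]furan-2(5H)-one | O=C1C=C[C@H](CO[Si](C)(C)C(C)(C)C)O1 | intermediate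
7 | vinylmagnesium bromide | C=C[Mg]Br | starting material
8 | (4S,5R)-4-ethenyl-5-[(TBS-oxy)methyl]oxolan-2-one | O=C1C[C@@H](C=C)[C@H](CO[Si](C)(C)C(C)(C)C)O1 | intermediate
9 | dibromotriphenyl-λ5-phosphane | BrP(Br)(c1ccccc1)(c1ccccc1)c1ccccc1 | starting material
10 | (4S,5R)-5-(bromomethyl)-4-ethenyloxolan-2-one | O=C1C[C@@H](C=C)[C@H](CBr)O1 | intermediate
11 | ozone | [O-][O+]=O | starting material
12 | (4R,5R)-5-(bromomethyl)-4-(1,2,4-trioxolan-3-yl)oxolan-2-one (trioxolane carbon undefined) | O=C1C[C@@H](C2OCOO2)[C@H](CBr)O1 | intermediate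
13 | (2R,3R)-2-(bromomethyl)-5-oxooxolane-3-carbaldehyde | O=C1C[C@@H](C=O)[C@H](CBr)O1 | intermediate
14 | 5-bromopent-2-yne | CC#CCCBr | starting material
15 | magnesium | [Mg] | starting material
16 | prop-2-yn-1-ol | C#CCO | starting material
17 | iodine | II | starting material
18 | pent-3-yn-1-ylmagnesium bromide | CC#CCC[Mg]Br | intermediate
19 | bromomagnesium alkoxide of (2Z)-2-[(bromomagnesio)methylidene]hept-5-yn-1-ol | CC#CCC/C(CO[Mg]Br)=C/[Mg]Br | intermediate
20 | (2Z)-2-(iodomethylidene)hept-5-yn-1-ol | CC#CCC/C(CO)=C/I | intermediate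
21 | tert-butyl{[(2Z)-2-(iodomethylidene)hept-5-yn-1-yl]oxy}dimethylsilane | CC#CCC/C(CO[Si](C)(C)C(C)(C)C)=C/I | intermediate
22 | chlorobis(cyclopentadienyl)hydridozirconium, Cp2Zr(H)Cl | [H][Zr](Cl)(C1C=CC=C1)C1C=CC=C1 | starting material
23 | N-bromosuccinimide | O=C1CCC(=O)N1Br | starting material
24 | chlorobis(cyclopentadienyl)[(2E,6Z)-7-iodo-6-[(TBS-oxy)methyl]hepta-2,6-dien-2-yl]zirconium | Cl[Zr](C1C=CC=C1)(C1C=CC=C1)/C(C)=C/CC/C(CO[Si](C)(C)C(C)(C)C)=C/I | intermediate
25 | {[(2Z,5E)-6-bromo-2-(iodomethylidene)hept-5-en-1-yl]oxy}(tert-butyl)dimethylsilane | Br/C(C)=C/CC/C(CO[Si](C)(C)C(C)(C)C)=C/I | intermediate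
26 | (4S,5R)-5-(bromomethyl)-4-{(1R,2Z,6E)-7-bromo-1-hydroxy-3-[(TBS-oxy)methyl]octa-2,6-dien-1-yl}oxolan-2-one | O=C1C[C@@H]([C@H](O)/C=C(CO[Si](C)(C)C(C)(C)C)/CC/C=C(C)/Br)[C@H](CBr)O1 | intermediate
27 | triethylsilyl trifluoromethanesulfonate | CC[Si](CC)(CC)OS(=O)(=O)C(F)(F)F | starting material
28 | (4R,5R)-5-(bromomethyl)-4-{(1R,2Z,6E)-7-bromo-3-[(TBS-oxy)methyl]-1-(TES-oxy)octa-2,6-dien-1-yl}oxolan-2-one | O=C1C[C@@H]([C@H](O[Si](CC)(CC)CC)/C=C(CO[Si](C)(C)C(C)(C)C)/CC/C=C(C)/Br)[C@H](CBr)O1 | intermediate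
29 | (3aR,4R,5Z,9E,11aS)-10-methyl-6-[(TBS-oxy)methyl]-4-(TES-oxy)-3a,4,7,8,11,11a-hexahydrocyclodeca[b]furan-2(3H)-one | O=C1O[C@H]2C/C(C)=C/CC/C(CO[Si](C)(C)C(C)(C)C)=C/[C@@H](O[Si](CC)(CC)CC)[C@@H]2C1 | intermediate
30 | N,N-dimethylmethaniminium iodide (Eschenmoser's salt) | C=[N+](C)C.[I-] | starting material
31 | iodomethane | CI | starting material
32 | 3-[(dimethylamino)methyl] derivative of 29 (C11 epimers) | CN(C)CC1C(=O)O[C@H]2C/C(C)=C/CC/C(CO[Si](C)(C)C(C)(C)C)=C/[C@@H](O[Si](CC)(CC)CC)[C@H]12 | intermediate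
33 | 3-[(trimethylammonio)methyl] derivative of 29, iodide (C11 epimers) | C[N+](C)(C)CC1C(=O)O[C@H]2C/C(C)=C/CC/C(CO[Si](C)(C)C(C)(C)C)=C/[C@@H](O[Si](CC)(CC)CC)[C@H]12.[I-] | intermediate
34 | (3aR,4R,5Z,9E,11aS)-10-methyl-3-methylidene-6-[(TBS-oxy)methyl]-4-(TES-oxy)-3a,4,7,8,11,11a-hexahydrocyclodeca[b]furan-2(3H)-one | C=C1C(=O)O[C@H]2C/C(C)=C/CC/C(CO[Si](C)(C)C(C)(C)C)=C/[C@@H](O[Si](CC)(CC)CC)[C@H]12 | intermediate
35 | (3aS,4R,5Z,9E,11aS)-4-hydroxy-10-methyl-3-methylidene-6-[(TBS-oxy)methyl]-3a,4,7,8,11,11a-hexahydrocyclodeca[b]furan-2(3H)-one | C=C1C(=O)O[C@H]2C/C(C)=C/CC/C(CO[Si](C)(C)C(C)(C)C)=C/[C@@H](O)[C@H]12 | intermediate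
36 | (TBS-oxy)acetaldehyde | O=CCO[Si](C)(C)C(C)(C)C | starting material
37 | ethyl 2-(triphenyl-λ5-phosphanylidene)propanoate | CCOC(=O)C(C)=P(c1ccccc1)(c1ccccc1)c1ccccc1 | starting material
38 | ethyl (2E)-2-methyl-4-(TBS-oxy)but-2-enoate | CCOC(=O)/C(C)=C/CO[Si](C)(C)C(C)(C)C | intermediate
39 | lithium hydroxide | [Li+].[OH-] | starting material
40 | (2E)-2-methyl-4-(TBS-oxy)but-2-enoic acid | OC(=O)/C(C)=C/CO[Si](C)(C)C(C)(C)C | intermediate
41 | (3aR,4R,5Z,9E,11aS)-10-methyl-3-methylidene-2-oxo-6-[(TBS-oxy)methyl]-2,3,3a,4,7,8,11,11a-octahydrocyclodeca[b]furan-4-yl (2E)-2-methyl-4-(TBS-oxy)but-2-enoate | C=C1C(=O)O[C@H]2C/C(C)=C/CC/C(CO[Si](C)(C)C(C)(C)C)=C/[C@@H](OC(=O)/C(C)=C/CO[Si](C)(C)C(C)(C)C)[C@H]12 | intermediate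
42 | (3aR,4R,5Z,9E,11aS)-6-(hydroxymethyl)-10-methyl-3-methylidene-2-oxo-2,3,3a,4,7,8,11,11a-octahydrocyclodeca[b]furan-4-yl (2E)-4-hydroxy-2-methylbut-2-enoate | C=C1C(=O)O[C@H]2C/C(C)=C/CC/C(CO)=C/[C@@H](OC(=O)/C(C)=C/CO)[C@H]12 | target

**Step count and risks**

Total step count: 17. Longest linear sequence: 12 steps (steps 1–5, 9–13, 16, 17).

Steps most likely to fail:

1. Step 11 (ring closure). The C9 radical may escape capture at the alkenylnickel centre, so that oligomerisation, hydrodebromination or reductive opening of the bromolactone outruns cyclisation. The fallback closes the same bond by the known nickel-catalysed reductive alkyne–epoxide coupling. It sets out from 13 and 21 (alkyne not yet hydrozirconated) and comes back at 29. CrCl2/NiCl2 coupling of 13 with 21 would give the alkynyl allylic alcohol F1. Et3SiOTf and 2,6-lutidine would give its triethylsilyl ether F2. NaOMe in MeOH at 0 °C would open the lactone and let the C8 alkoxide displace the C9 bromide, giving the epoxy methyl ester F3 with C8 unchanged. Ni(C8H12)2 (bis(cycloocta-1,5-diene)nickel), PBu3 and BEt3 at high dilution should then add C9 and hydrogen syn across the C10≡C1 alkyne with opening at the terminal epoxide carbon. This would give the ten-membered hydroxy ester F4 with the E olefin, which catalytic TsOH would lactonise to 29. Whether the alkyne inserts to give the ten-membered endocyclic olefin or a nine-membered ring with an exocyclic olefin is the open point of this fallback.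

2. Step 9 (fragment union). The β-acyloxy aldehyde 13 may epimerise at C7 or lose the lactone carboxylate by β-elimination, and facial selectivity at C6 may be poor. The fallback replaces substrate control by reagent control; it sets out from the crude product of step 9 (26 together with its C6 epimer F5) and comes back at 26. Dess–Martin periodinane buffered with NaHCO3 would oxidise the mixture to the enone F6. Reduction with catecholborane and (R)-1-methyl-3,3-diphenyltetrahydro-1H,3H-pyrrolo[1,2-c][1,3,2]oxazaborole (CBS reduction, alkenyl arm taken as the large group) at −78 °C is expected to return the (6R) alcohol 26.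

3. Step 8 (alkenyl bromide). Hydrozirconation may add zirconium to either alkyne carbon, giving constitutional isomers that cannot be separated at the stage of 25. The fallback fixes the regiochemistry before the chain is assembled; it sets out from 16 and comes back at 25. Commercial pent-3-yn-1-ol F7 would be hydrozirconated and brominated (Cp2Zr(H)Cl, then NBS) to (3E)-4-bromopent-3-en-1-ol F8, where regioisomers should be separable by chromatography. CBr4/PPh3 would give (2E)-2,5-dibromopent-2-ene F9, and Mg should insert selectively into the sp3 carbon–bromine bond to give the Grignard reagent F10. CuI-catalysed addition of F10 to 16 and iodinolysis would give (2Z,5E)-6-bromo-2-(iodomethylidene)hept-5-en-1-ol F11, which TBSCl and imidazole convert into 25.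

Further compounds

F1 | step 11 | (4S,5R)-5-(bromomethyl)-4-{(1R,2Z)-1-hydroxy-3-[(TBS-oxy)methyl]oct-2-en-6-yn-1-yl}oxolan-2-one | O=C1C[C@@H]([C@H](O)/C=C(CO[Si](C)(C)C(C)(C)C)/CCC#CC)[C@H](CBr)O1
F2 | step 11 | triethylsilyl ether of F1 at the C6 oxygen | O=C1C[C@@H]([C@H](O[Si](CC)(CC)CC)/C=C(CO[Si](C)(C)C(C)(C)C)/CCC#CC)[C@H](CBr)O1
F3 | step 11 | methyl ester with C8–C9 oxirane, C6 TES ether and C10≡C1 alkyne (C6, C7, C8 as in 28) | COC(=O)C[C@@H]([C@H](O[Si](CC)(CC)CC)/C=C(CO[Si](C)(C)C(C)(C)C)/CCC#CC)[C@@H]1CO1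
F4 | step 11 | ten-membered hydroxy methyl ester (seco-lactone of 29, free C8 hydroxyl) | O[C@H]1C/C(C)=C/CC/C(CO[Si](C)(C)C(C)(C)C)=C/[C@@H](O[Si](CC)(CC)CC)[C@@H]1CC(=O)OC
F5 | step 9 | C6 epimer of 26 (1S carbinol) | O=C1C[C@@H]([C@@H](O)/C=C(CO[Si](C)(C)C(C)(C)C)/CC/C=C(C)/Br)[C@H](CBr)O1
F6 | step 9 | C6 ketone (enone) derived from 26 and F5 | O=C1C[C@@H](C(=O)/C=C(CO[Si](C)(C)C(C)(C)C)/CC/C=C(C)/Br)[C@H](CBr)O1
F7 | step 8 | pent-3-yn-1-ol | CC#CCCO
F8 | step 8 | (3E)-4-bromopent-3-en-1-ol | Br/C(C)=C/CCO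
F9 | step 8 | (2E)-2,5-dibromopent-2-ene | Br/C(C)=C/CCBr
F10 | step 8 | [(3E)-4-bromopent-3-en-1-yl]magnesium bromide | Br/C(C)=C/CC[Mg]Br
F11 | step 8 | (2Z,5E)-6-bromo-2-(iodomethylidene)hept-5-en-1-ol | Br/C(C)=C/CC/C(CO)=C/I
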